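**Retrosynthetic overview**

1. Atom labels: ring A is the cyclopentenone C1 (C=O), C2 (=C–OMe), C3 (=C–aryl), C4 (spiro carbon), C5 (C(OMe)aryl); the oxirane is C4, C6H2 and O. The route rests on the adjacent fully substituted carbons C4 and C5: C5 carries what an aryl carbene carbon plus methanol supply, and C4 what a ketone carbonyl flanked by CH2Cl and an aroyl group supplies.
2. Key disconnection: C5–OMe and C4–C5 are made in one step from diazoketone 7, methanol 13 and chloromethyl dione 12 under Rh2(OAc)4 and a chiral phosphoric acid. Both stereocenters arise there and no ring is formed.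
3. The carbene carbon bears a methoxyacetyl group (C1, C2 and the C2 methoxy group), so coupling product 15 is already the complete 1,4-diketone. An ester at C1 would later force a phosphonate anion to choose a neopentyl ester over an aryl ketone and an oxirane.
4. Ring order: the oxirane first (C4–O onto C6–Cl, step 9), then ring A (C2=C3 by intramolecular aldol condensation, step 10); fluoride then frees both phenols.
5. 7 comes from 4-bromophenol and methyl glycidyl ether in four steps; 12 comes from 4'-hydroxypropiophenone in three steps.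

Key step: step 8

Assumption: the sense of induction of the phosphoric acid in step 8 cannot be predicted with confidence; the route is written for the enantiomer of the acid that delivers the drawn configuration, which a first trial would identify.

**Route**

Step 1
Reactants: 1 4-bromophenol
Product: 2 (4-bromophenoxy)triisopropylsilane
Conditions: TIPSCl, imidazole, DMF, rt
Reagents that add atoms: chlorotriisopropylsilane, CC(C)[Si](Cl)(C(C)C)C(C)C
Why: Imidazole-mediated O-silylation of the phenol (silyl ether protection) gives a hindered aryl triisopropylsilyl ether chosen to withstand the Grignard, amine-base and alkoxide steps that follow.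

Step 2
Reactants: 2 (4-bromophenoxy)triisopropylsilane; 3 2-(methoxymethyl)oxirane (racemic)
Product: 5 1-methoxy-3-[4-(triisopropylsilyloxy)phenyl]propan-2-ol (racemic), via [4-(triisopropylsilyloxy)phenyl]magnesium bromide 4 (not isolated)
Conditions: Mg, THF, reflux; then CuI (10 mol%), 3, THF, −30 → 0 °C; aq. NH4Cl
Reagents that add atoms: none
Why: Grignard formation followed by copper-catalysed SN2 opening of the terminal epoxide at its unsubstituted carbon should give the secondary alcohol, whose stereocenter is removed in step 3, so racemic 3 suffices.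

Step 3
Reactants: 5 1-methoxy-3-[4-(triisopropylsilyloxy)phenyl]propan-2-ol
Product: 6 1-methoxy-3-[4-(triisopropylsilyloxy)phenyl]propan-2-one
Conditions: Dess–Martin periodinane, NaHCO3, CH2Cl2, 0 °C → rt
Reagents that add atoms: none
Why: Dess–Martin oxidation converts the secondary alcohol into the benzyl ketone under buffered, non-enolising conditions that leave the silyl ether and the methyl ether untouched.

Step 4
Reactants: 6 1-methoxy-3-[4-(triisopropylsilyloxy)phenyl]propan-2-one
Product: 7 1-diazo-3-methoxy-1-[4-(triisopropylsilyloxy)phenyl]propan-2-one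
Conditions: 4-acetamidobenzenesulfonyl azide, DBU, MeCN, 0 °C → rt
Reagents that add atoms: 4-acetamidobenzenesulfonyl azide, CC(=O)Nc1ccc(cc1)S(=O)(=O)N=[N+]=[N-]
Why: Regitz diazo transfer, in which DBU deprotonates the benzylic CH2 (far more acidic than the CH2OMe on the other side of the ketone) and the enolate takes N2 from the sulfonyl azide, as is standard for arylacetones.

Step 5
Reactants: 8 4'-hydroxypropiophenone
Product: 9 1-[4-(triisopropylsilyloxy)phenyl]propan-1-one
Conditions: TIPSCl, imidazole, DMF, rt
Reagents that add atoms: chlorotriisopropylsilane, CC(C)[Si](Cl)(C(C)C)C(C)C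
Why: Imidazole-mediated O-silylation of the phenol (silyl ether protection), needed because a free phenol would take up the rhodium carbene in step 8.

Step 6
Reactants: 9 1-[4-(triisopropylsilyloxy)phenyl]propan-1-one
Product: 10 1-[4-(triisopropylsilyloxy)phenyl]propane-1,2-dione
Conditions: SeO2, 1,4-dioxane/H2O, 100 °C
Reagents that add atoms: selenium dioxide, O=[Se]=O
Why: Riley oxidation, in which SeO2 oxidises the only enolisable α-methylene of the aryl ketone to a carbonyl group, the standard passage from propiophenones to 1-arylpropane-1,2-diones.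

Step 7
Reactants: 10 1-[4-(triisopropylsilyloxy)phenyl]propane-1,2-dione
Product: 12 3-chloro-1-[4-(triisopropylsilyloxy)phenyl]propane-1,2-dione, via trimethylsilyl enol ether 11 (not isolated)
Conditions: Me3SiOTf, Et3N, CH2Cl2, 0 °C; filtration through a short plug; then NCS, THF, 0 °C → rt
Reagents that add atoms: N-chlorosuccinimide, O=C1CCC(=O)N1Cl
Why: Soft enolisation can only take place at the methyl group (C6), and electrophilic chlorination of the resulting silyl enol ether by NCS should stop at the monochloride and spare the silyloxy-substituted ring.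

Step 8
Reactants: 7 1-diazo-3-methoxy-1-[4-(triisopropylsilyloxy)phenyl]propan-2-one; 12 3-chloro-1-[4-(triisopropylsilyloxy)phenyl]propane-1,2-dione; 13 methanol
Product: 15 (2R,3R)-2-(chloromethyl)-2-hydroxy-3,5-dimethoxy-1,3-bis[4-(triisopropylsilyloxy)phenyl]pentane-1,4-dione, via protic oxonium ylide 14 (not isolated)
Conditions: Rh2(OAc)4 (2 mol%), 3,3'-bis(2,4,6-triisopropylphenyl)-1,1'-binaphthyl-2,2'-diyl hydrogen phosphate (10 mol%, whichever enantiomer leads to the (2R,3R) isomer), MeOH (1.5 equiv), 3 Å MS, CH2Cl2, −20 °C, 7 added over 3 h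
Reagents that add atoms: none
Why: Proposed new method: Rh2(OAc)4 converts 7 into a rhodium carbene, methanol adds through oxygen to give the protic oxonium ylide 14 (C5–OMe bond), and this enol-type nucleophile should add through C5 to the C4 carbonyl of 12 held by the phosphoric acid (C4–C5 bond) before the 1,2-proton shift that would end in plain O–H insertion. The closest known reaction type is the dirhodium carboxylate and chiral phosphoric acid co-catalysed three-component coupling of aryldiazoacetates with alcohols and activated carbonyl compounds or imines (aldol- and Mannich-type trapping of oxonium ylides), together with heteroatom–hydrogen insertions of α-aryl-α-diazoketones through enol intermediates under the same catalyst pair; new here are the diazoketone as ylide precursor, methanol as the alcohol and a 1,2-dione as acceptor. No ring is closed. Both stereocenters (C4 and C5) are set here by the phosphate, which is expected to bind the ylide O–H and the dione carbonyl in one hydrogen-bonded assembly and so fix the enol face, the ketone face and their mutual approach; the (2R,3R) isomer, with OMe and OH on opposite faces of the later ring A, is the one required. The step needs attack at the chloromethyl ketone and not at the aryl ketone, which the substrate secures because the aryl ketone is deactivated by conjugation with the 4-silyloxyphenyl ring while the other carbonyl carries the inductively activating CH2Cl. Slow addition of 7 and a small excess of methanol are meant to hold back O–H insertion and carbene dimerisation.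

Step 9
Reactants: 15 (2R,3R)-2-(chloromethyl)-2-hydroxy-3,5-dimethoxy-1,3-bis[4-(triisopropylsilyloxy)phenyl]pentane-1,4-dione
Product: 16 (1R)-1,3-dimethoxy-1-[(2R)-2-[4-(triisopropylsilyloxy)benzoyl]oxiran-2-yl]-1-[4-(triisopropylsilyloxy)phenyl]propan-2-one
Conditions: DBU, MeCN, 0 °C → rt
Reagents that add atoms: none
Why: Intramolecular Williamson etherification (3-exo-tet closure of a chlorohydrin), in which the amidine base deprotonates only the tertiary hydroxyl and substitution takes place at C6, so the configuration of C4 is retained.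

Step 10
Reactants: 16 (1R)-1,3-dimethoxy-1-[(2R)-2-[4-(triisopropylsilyloxy)benzoyl]oxiran-2-yl]-1-[4-(triisopropylsilyloxy)phenyl]propan-2-one
Product: 18 (3R,4R)-4,6-dimethoxy-4,7-bis[4-(triisopropylsilyloxy)phenyl]-1-oxaspiro[2.4]hept-6-en-5-one, via cyclic aldol 17 (not isolated)
Conditions: KOtBu (1.1 equiv), THF/t-BuOH, −20 °C → rt
Reagents that add atoms: none
Why: Intramolecular aldol condensation of a 1,4-diketone, in which C2 is the only enolisable carbon, its enolate adds to the C3 aryl ketone in a 5-(enolexo)-exo-trig closure and E1cB loss of water gives the conjugated methoxy enone, while C4 and C5 carry no hydrogen and cannot epimerise.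

Step 11
Reactants: 18 (3R,4R)-4,6-dimethoxy-4,7-bis[4-(triisopropylsilyloxy)phenyl]-1-oxaspiro[2.4]hept-6-en-5-one
Product: 19 (3R,4R)-4,7-bis(4-hydroxyphenyl)-4,6-dimethoxy-1-oxaspiro[2.4]hept-6-en-5-one
Conditions: Bu4NF, AcOH, THF, 0 °C
Reagents that add atoms: none
Why: Fluoride cleavage of the two aryl silyl ethers, buffered with acetic acid so that the phenoxides are protonated at once and neither the oxirane nor the tertiary benzylic methyl ether at C5 is exposed to base.

**Compound list**

1 | 4-bromophenol | Oc1ccc(Br)cc1 | starting material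
2 | (4-bromophenoxy)triisopropylsilane | CC(C)[Si](Oc1ccc(Br)cc1)(C(C)C)C(C)C | intermediate
3 | 2-(methoxymethyl)oxirane (methyl glycidyl ether, racemic) | COCC1CO1 | starting material
4 | [4-(triisopropylsilyloxy)phenyl]magnesium bromide | CC(C)[Si](Oc1ccc([Mg]Br)cc1)(C(C)C)C(C)C | intermediate
5 | 1-methoxy-3-[4-(triisopropylsilyloxy)phenyl]propan-2-ol (racemic) | COCC(O)Cc1ccc(O[Si](C(C)C)(C(C)C)C(C)C)cc1 | intermediate
6 | 1-methoxy-3-[4-(triisopropylsilyloxy)phenyl]propan-2-one | COCC(=O)Cc1ccc(O[Si](C(C)C)(C(C)C)C(C)C)cc1 | intermediate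
7 | 1-diazo-3-methoxy-1-[4-(triisopropylsilyloxy)phenyl]propan-2-one | COCC(=O)C(=[N+]=[N-])c1ccc(O[Si](C(C)C)(C(C)C)C(C)C)cc1 | intermediate
8 | 4'-hydroxypropiophenone | CCC(=O)c1ccc(O)cc1 | starting material
9 | 1-[4-(triisopropylsilyloxy)phenyl]propan-1-one | CCC(=O)c1ccc(O[Si](C(C)C)(C(C)C)C(C)C)cc1 | intermediate
10 | 1-[4-(triisopropylsilyloxy)phenyl]propane-1,2-dione | CC(=O)C(=O)c1ccc(O[Si](C(C)C)(C(C)C)C(C)C)cc1 | intermediate
11 | 1-[4-(triisopropylsilyloxy)phenyl]-2-(trimethylsilyloxy)prop-2-en-1-one | C=C(O[Si](C)(C)C)C(=O)c1ccc(O[Si](C(C)C)(C(C)C)C(C)C)cc1 | intermediate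
12 | 3-chloro-1-[4-(triisopropylsilyloxy)phenyl]propane-1,2-dione | O=C(CCl)C(=O)c1ccc(O[Si](C(C)C)(C(C)C)C(C)C)cc1 | intermediate
13 | methanol | CO | starting material
14 | protic oxonium ylide from the carbene of 7 and methanol | COCC(=O)[C-]([OH+]C)c1ccc(O[Si](C(C)C)(C(C)C)C(C)C)cc1 | intermediate
15 | (2R,3R)-2-(chloromethyl)-2-hydroxy-3,5-dimethoxy-1,3-bis[4-(triisopropylsilyloxy)phenyl]pentane-1,4-dione | COCC(=O)[C@@](OC)(c1ccc(O[Si](C(C)C)(C(C)C)C(C)C)cc1)[C@](O)(CCl)C(=O)c1ccc(O[Si](C(C)C)(C(C)C)C(C)C)cc1 | intermediate
16 | (1R)-1,3-dimethoxy-1-[(2R)-2-[4-(triisopropylsilyloxy)benzoyl]oxiran-2-yl]-1-[4-(triisopropylsilyloxy)phenyl]propan-2-one | COCC(=O)[C@@](OC)(c1ccc(O[Si](C(C)C)(C(C)C)C(C)C)cc1)[C@]1(CO1)C(=O)c1ccc(O[Si](C(C)C)(C(C)C)C(C)C)cc1 | intermediate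
17 | 7-hydroxy-4,6-dimethoxy-4,7-bis[4-(triisopropylsilyloxy)phenyl]-1-oxaspiro[2.4]heptan-5-one (spiro carbon and C4 arranged as in 18; mixture of epimers at C6 and C7) | COC1C(O)(c2ccc(O[Si](C(C)C)(C(C)C)C(C)C)cc2)[C@@]2(CO2)[C@](OC)(c2ccc(O[Si](C(C)C)(C(C)C)C(C)C)cc2)C1=O | intermediate
18 | (3R,4R)-4,6-dimethoxy-4,7-bis[4-(triisopropylsilyloxy)phenyl]-1-oxaspiro[2.4]hept-6-en-5-one | COC1=C(c2ccc(O[Si](C(C)C)(C(C)C)C(C)C)cc2)[C@@]2(CO2)[C@](OC)(c2ccc(O[Si](C(C)C)(C(C)C)C(C)C)cc2)C1=O | intermediate
19 | (3R,4R)-4,7-bis(4-hydroxyphenyl)-4,6-dimethoxy-1-oxaspiro[2.4]hept-6-en-5-one (CNP0504072.1) | COC1=C(c2ccc(O)cc2)[C@@]2(CO2)[C@](OC)(c2ccc(O)cc2)C1=O | target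

**Step count**

Total: 11 steps. Longest linear sequence: 8 steps (1, 2, 3, 4, 8, 9, 10, 11).

**Steps most likely to fail**

Step 8 (proposed new method). The 1,2-proton shift of ylide 14 (plain O–H insertion) may outrun addition to 12, or the addition may proceed with poor facial and relative control. The fallback uses known reactions, sets out from 7 and 12 and comes back at 15. Rh2(OAc)4-catalysed O–H insertion of 7 into methanol should give racemic 1,3-dimethoxy-1-[4-(triisopropylsilyloxy)phenyl]propan-2-one F1. Soft enolisation (Me3SiOTf, Et3N) at the more acidic benzylic carbon should give 1,3-dimethoxy-1-[4-(triisopropylsilyloxy)phenyl]-2-(trimethylsilyloxy)prop-1-ene F2. A Mukaiyama aldol addition of F2 to 12, catalysed by Cu(OTf)2 with chiral 2,2'-(propane-2,2-diyl)bis(4-tert-butyl-4,5-dihydrooxazole) (enantiomer chosen for the configuration of 15), should then give the trimethylsilyl ether of 15 F3. In that addition the dione chelates divalent copper through both carbonyl oxygens and reacts at the less hindered chloromethyl ketone. Dilute citric acid in methanol converts F3 into 15. If the copper complex gives insufficient enantiomeric purity, the TiCl4-promoted racemic addition followed by preparative chromatography on a chiral stationary phase leads to the same 15.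

Step 9. The tertiary alkoxide of 15 may fragment by retro-aldol cleavage of the C4–C5 bond instead of displacing chloride. The fallback sets out from 11 and comes back at 16. N-Bromosuccinimide in place of NCS should give 3-bromo-1-[4-(triisopropylsilyloxy)phenyl]propane-1,2-dione F4. F4 replaces 12 in step 8 and should give the bromohydrin (2R,3R)-2-(bromomethyl)-2-hydroxy-3,5-dimethoxy-1,3-bis[4-(triisopropylsilyloxy)phenyl]pentane-1,4-dione F5. Ag2O in CH2Cl2 at room temperature then closes the oxirane by silver-assisted bromide abstraction, without a free alkoxide, to give 16.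

Step 10. The alkoxide base may strip the silyl group from the aroyl ring before ring closure, after which the phenoxide deactivates the C3 ketone. Alternatively the C3 aldolate may attack the neighbouring oxirane (Payne-type migration) faster than water is lost. The fallback sets out from 16 and comes back at 18. LiN(SiMe3)2 in THF at −78 °C forms the C2 lithium enolate, which should close to cyclic aldol 17, isolated after a cold quench with AcOH; at that temperature the lithium aldolate should neither desilylate nor migrate. Trifluoroacetic anhydride, pyridine and 4-(dimethylamino)pyridine at 0 °C convert the tertiary alcohol into the trifluoroacetate of 17 F6. DBU in CH2Cl2 then removes trifluoroacetic acid by E1cB elimination to give 18.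

**Further compounds**

F1 | step 8 | 1,3-dimethoxy-1-[4-(triisopropylsilyloxy)phenyl]propan-2-one (racemic) | COCC(=O)C(OC)c1ccc(O[Si](C(C)C)(C(C)C)C(C)C)cc1
F2 | step 8 | 1,3-dimethoxy-1-[4-(triisopropylsilyloxy)phenyl]-2-(trimethylsilyloxy)prop-1-ene (E/Z mixture) | COCC(O[Si](C)(C)C)=C(OC)c1ccc(O[Si](C(C)C)(C(C)C)C(C)C)cc1
F3 | step 8 | (2R,3R)-2-(chloromethyl)-3,5-dimethoxy-1,3-bis[4-(triisopropylsilyloxy)phenyl]-2-(trimethylsilyloxy)pentane-1,4-dione | COCC(=O)[C@@](OC)(c1ccc(O[Si](C(C)C)(C(C)C)C(C)C)cc1)[C@](O[Si](C)(C)C)(CCl)C(=O)c1ccc(O[Si](C(C)C)(C(C)C)C(C)C)cc1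
F4 | step 9 | 3-bromo-1-[4-(triisopropylsilyloxy)phenyl]propane-1,2-dione | O=C(CBr)C(=O)c1ccc(O[Si](C(C)C)(C(C)C)C(C)C)cc1
F5 | step 9 | (2R,3R)-2-(bromomethyl)-2-hydroxy-3,5-dimethoxy-1,3-bis[4-(triisopropylsilyloxy)phenyl]pentane-1,4-dione | COCC(=O)[C@@](OC)(c1ccc(O[Si](C(C)C)(C(C)C)C(C)C)cc1)[C@](O)(CBr)C(=O)c1ccc(O[Si](C(C)C)(C(C)C)C(C)C)cc1
F6 | step 10 | 4,6-dimethoxy-5-oxo-4,7-bis[4-(triisopropylsilyloxy)phenyl]-1-oxaspiro[2.4]heptan-7-yl trifluoroacetate (spiro carbon and C4 arranged as in 18) | COC1C(OC(=O)C(F)(F)F)(c2ccc(O[Si](C(C)C)(C(C)C)C(C)C)cc2)[C@@]2(CO2)[C@](OC)(c2ccc(O[Si](C(C)C)(C(C)C)C(C)C)cc2)C1=O
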